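**Plan**

1. Cuts: the three trisubstituted alkenes go back to terminal alkenes (cross-metathesis) and the C3a=C7a double bond to a single bond (dehydrogenation). Then C2–C3 and C3a–C7a are cut together (Prins–pinacol), giving a cyclopentane cis-diol acetal and an α-silyloxy aldehyde. The cyclopentane goes back through C7 allylation, O1–C7a conjugate addition, C7 acylation and vinyl addition to 2-allyl-2-methylcyclopentane-1,3-dione.
2. Enabling feature: the C4 ketone sits on C3a, the ring-fusion carbon next to the oxygen-bearing C7a of the dihydrofuran ring (O1, C2, C3, C3a, C7a). This 3-acyltetrahydrofuran (β-alkoxy ketone) pattern inside the cyclohexanedione ring (C3a to C7a) is the product pattern of a Prins–pinacol rearrangement, so the carbocycle can come from a cyclopentane by one-carbon ring expansion while the oxygen ring is annulated.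
3. Forward order: the cyclopentane (a temporary ring) is decorated first; the tetrahydrofuran ring and the six-membered ring arise together in the key step; the C3a=C7a unsaturation, the prenyl termini and the free carbinol follow.
4. Stereochemistry: C5 comes from a Corey–Bakshi–Shibata desymmetrization. It is relayed through temporary centres of the cyclopentane: vinyl addition anti to allyl, boron-tethered cis delivery of O1 (sets C7a), allylation at C7 anti to O1, and a chair Prins transition state that passes the C7a configuration to C2 before C7a is flattened. The side-chain carbinol comes from (R)-2-methylglycidol.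

Key step: step 15

Remark: locants O1, C2, C3, C3a, C4 to C7 and C7a are those of the 1-benzofuran core of the target and are also used for the atoms that become these positions; the vinylogous-ester unsaturation is assumed to be best introduced by dehydrogenation after the key step.

**Route**

Step 1
Reactants: 1 (R)-2-methylglycidol
Product: 2 (S)-2-methylhex-5-ene-1,2-diol
Conditions: CH2=CHCH2MgBr (3 equiv), CuI (10 mol%), THF, −40 → 0 °C; aq. NH4Cl
Reagents that add atoms: allylmagnesium bromide, C=CC[Mg]Br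
Why: Copper-catalysed Grignard opening of the epoxide at its unsubstituted CH2 carbon does not touch the quaternary centre, so the side-chain carbinol configuration is taken from the chiral pool.

Step 2
Reactants: 2 (S)-2-methylhex-5-ene-1,2-diol
Product: 3 (S)-2-methyl-1,2-bis(triethylsilyloxy)hex-5-ene
Conditions: Et3SiOTf (2.4 equiv), 2,6-lutidine, CH2Cl2, 0 °C
Reagents that add atoms: triethylsilyl trifluoromethanesulfonate, CC[Si](CC)(CC)OS(=O)(=O)C(F)(F)F
Why: Silylation with a silyl triflate should cover the hindered tertiary hydroxyl as well as the primary one.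

Step 3
Reactants: 3 (S)-2-methyl-1,2-bis(triethylsilyloxy)hex-5-ene
Product: 4 (S)-2-methyl-2-(triethylsilyloxy)hex-5-enal
Conditions: (COCl)2, DMSO, CH2Cl2, −78 → −30 °C; Et3N, −78 → 0 °C
Reagents that add atoms: none
Why: Swern oxidation, in which the chlorosulfonium reagent cleaves and oxidizes the unhindered primary triethylsilyl ether in place while the tertiary silyl ether stays; the aldehyde has no α-hydrogen, so the carbinol centre cannot epimerize.

Step 4
Reactants: 5 2-allyl-2-methylcyclopentane-1,3-dione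
Product: 6 (2R,3R)-2-allyl-3-hydroxy-2-methylcyclopentan-1-one
Conditions: (S)-2-methyl-CBS-oxazaborolidine (20 mol%), catecholborane, toluene, −78 °C; MeOH, aq. NaHCO3
Reagents that add atoms: none
Why: Corey–Bakshi–Shibata reduction used as a desymmetrization: the catalyst should select one of the two enantiotopic carbonyl groups and deliver hydride to the methyl-bearing face, which sets the quaternary carbon (the later C5) together with a temporary carbinol whose OH is cis to allyl; the catalyst antipode is chosen for the (2R,3R) series.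

Step 5
Reactants: 6 (2R,3R)-2-allyl-3-hydroxy-2-methylcyclopentan-1-one
Product: 7 (2R,3R)-2-allyl-2-methyl-3-(triethylsilyloxy)cyclopentan-1-one
Conditions: Et3SiCl, imidazole, CH2Cl2, rt
Reagents that add atoms: chlorotriethylsilane, CC[Si](Cl)(CC)CC
Why: Silylation removes the free alkoxide (no chelation, no retro-aldol in the next step) and adds bulk to the allyl face of the ketone.

Step 6
Reactants: 7 (2R,3R)-2-allyl-2-methyl-3-(triethylsilyloxy)cyclopentan-1-one
Product: 9 (1R,2R,3R)-2-allyl-2-methyl-1-vinylcyclopentane-1,3-diol, via silyl-protected vinyl adduct 8 (not isolated)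
Conditions: CH2=CHMgBr, CeCl3, THF, −78 °C; then 1 M HCl, THF, 0 °C
Reagents that add atoms: vinylmagnesium bromide, C=C[Mg]Br
Why: Organocerium 1,2-addition to a hindered enolizable ketone should occur from the methyl-bearing face, away from the allyl and silyloxy groups, placing the new tertiary OH cis to allyl; the acidic work-up removes the triethylsilyl ether.

Step 7
Reactants: 9 (1R,2R,3R)-2-allyl-2-methyl-1-vinylcyclopentane-1,3-diol
Product: 10 (2S,3R)-2-allyl-3-hydroxy-2-methyl-3-vinylcyclopentan-1-one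
Conditions: Dess–Martin periodinane, NaHCO3, CH2Cl2, 0 °C → rt
Reagents that add atoms: none
Why: Dess–Martin oxidation acts only on the secondary alcohol and restores the ketone that becomes C6.

Step 8
Reactants: 10 (2S,3R)-2-allyl-3-hydroxy-2-methyl-3-vinylcyclopentan-1-one
Product: 11 (2S,3R)-2-allyl-2-methyl-3-(trimethylsilyloxy)-3-vinylcyclopentan-1-one
Conditions: 1-(trimethylsilyl)imidazole, CH2Cl2, rt
Reagents that add atoms: 1-(trimethylsilyl)imidazole, C[Si](C)(C)n1ccnc1
Why: Silylation of the tertiary aldol-type hydroxyl guards against retro-aldol cleavage and O-acylation under the basic conditions of the next step.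

Step 9
Reactants: 11 (2S,3R)-2-allyl-2-methyl-3-(trimethylsilyloxy)-3-vinylcyclopentan-1-one
Product: 13 (2S,3R)-2-allyl-3-hydroxy-5-isobutyryl-2-methyl-3-vinylcyclopentan-1-one, via trimethylsilyl-protected diketone 12 (not isolated)
Conditions: LiN(SiMe3)2 (2.1 equiv), toluene, −78 → 0 °C; (CH3)2CHCOCl, 0 °C; then 1 M HCl, THF, rt
Reagents that add atoms: isobutyryl chloride, CC(C)C(Cl)=O
Why: Claisen-type C-acylation of the only possible lithium enolate (the other α-carbon is quaternary) gives the 2-acyl ketone while the β-position is still CH2, so no β-alkoxide elimination can occur; the acid work-up removes the trimethylsilyl ether.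

Step 10
Reactants: 13 (2S,3R)-2-allyl-3-hydroxy-5-isobutyryl-2-methyl-3-vinylcyclopentan-1-one
Product: 16 (4S,5S)-5-allyl-4-hydroxy-2-isobutyryl-5-methyl-4-vinylcyclopent-2-en-1-one, via selenide 14 (not isolated), via selenoxide 15 (not isolated)
Conditions: PhSeCl, pyridine, CH2Cl2, 0 °C; then 30% H2O2, 0 °C; crude product used at once
Reagents that add atoms: none
Why: α-Selenenylation of the enolized 1,3-diketone followed by selenoxide syn-elimination, whose only β-hydrogens are on the future C7a, gives the doubly activated enone.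

Step 11
Reactants: 16 (4S,5S)-5-allyl-4-hydroxy-2-isobutyryl-5-methyl-4-vinylcyclopent-2-en-1-one
Product: 18 (3aS,6S,6aR)-6-allyl-4-isobutyryl-6-methyl-2-phenyl-6a-vinyl-tetrahydro-4H-cyclopenta[d][1,3,2]dioxaborol-5-one, via boronic hemiester 17 (not isolated)
Conditions: PhB(OH)2 (1.2 equiv), iPr2NEt (20 mol%), 4 Å MS, CH2Cl2, rt
Reagents that add atoms: phenylboronic acid, OB(O)c1ccccc1
Why: Boronic acid hemiester-directed intramolecular oxa-Michael addition: the B–OH oxygen can reach the β-carbon only on the face of the tertiary oxygen, so the C7a oxygen is set cis to it and the product is the cis-fused cyclic boronate of a stabilized 1,3-diketone enol.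

Step 12
Reactants: 18 (3aS,6S,6aR)-6-allyl-4-isobutyryl-6-methyl-2-phenyl-6a-vinyl-tetrahydro-4H-cyclopenta[d][1,3,2]dioxaborol-5-one
Product: 19 (3aS,4S,6S,6aR)-4,6-diallyl-4-isobutyryl-6-methyl-2-phenyl-6a-vinyl-tetrahydro-4H-cyclopenta[d][1,3,2]dioxaborol-5-one
Conditions: allyl bromide, K2CO3, acetone, rt
Reagents that add atoms: allyl bromide, C=CCBr
Why: C-Alkylation of the 2-acylcyclopentanone enolate should occur on the convex face of the cis-fused bicycle, anti to the vicinal C–O bond, which sets the quaternary centre that becomes C7 (allyl trans to O1).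

Step 13
Reactants: 19 (3aS,4S,6S,6aR)-4,6-diallyl-4-isobutyryl-6-methyl-2-phenyl-6a-vinyl-tetrahydro-4H-cyclopenta[d][1,3,2]dioxaborol-5-one
Product: 20 (2S,3R,4S,5S)-2,5-diallyl-3,4-dihydroxy-5-isobutyryl-2-methyl-3-vinylcyclopentan-1-one
Conditions: 30% H2O2, pH 7 phosphate buffer, THF, 0 °C
Reagents that add atoms: none
Why: Oxidative cleavage of the boron–phenyl bond and hydrolysis of the borate release the cis-diol at neutral pH, which avoids retro-aldol opening of the β-hydroxy diketone.

Step 14
Reactants: 20 (2S,3R,4S,5S)-2,5-diallyl-3,4-dihydroxy-5-isobutyryl-2-methyl-3-vinylcyclopentan-1-one; 4 (S)-2-methyl-2-(triethylsilyloxy)hex-5-enal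
Product: 21 (3aS,4S,6S,6aR)-4,6-diallyl-4-isobutyryl-6-methyl-2-[(2S)-2-(triethylsilyloxy)hex-5-en-2-yl]-6a-vinyl-tetrahydro-4H-cyclopenta[d][1,3]dioxol-5-one (both acetal epimers)
Conditions: CSA (10 mol%), MgSO4, CH2Cl2, rt
Reagents that add atoms: none
Why: Acid-catalysed acetalization of a cis-1,2-diol with a non-enolizable aldehyde gives the cis-fused dioxolane; both acetal epimers give the same oxocarbenium ion in the next step.

Step 15
Reactants: 21 dioxolane acetal (3aS,4S,6S,6aR) described in step 14
Product: 24 (2S,3aS,5S,7S,7aR)-5,7-diallyl-7-isobutyryl-5-methyl-2-[(2S)-2-(triethylsilyloxy)hex-5-en-2-yl]hexahydro-1-benzofuran-4,6(2H,5H)-dione, via oxocarbenium ion 22 (not isolated), via oxanyl cation 23 (not isolated)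
Conditions: SnCl4 (3 equiv), CH2Cl2, −78 → −20 °C
Reagents that add atoms: none
Why: SnCl4 cleaves the acetal C–O bond on the tertiary (vinyl carbinol) oxygen to give the (E)-oxocarbenium ion 22 on O1, the vinyl terminus (C3) adds to its carbon (C2) in a Prins cyclization to oxanyl cation 23, and a pinacol 1,2-shift of C7a from the carbinol carbon to the cationic C3a, pushed by the tin alkoxide, makes the C3a–C7a bond and the C4 ketone. The closest known reaction type is the Prins–pinacol ring-enlarging tetrahydrofuran annulation of acetals of 1-alkenylcycloalkane-1,2-diols. The tetrahydrofuran ring closes by a 6-endo-trig Prins closure to an oxane followed by ring contraction in the pinacol shift, and the six-membered carbocycle is not closed but arises by one-carbon ring expansion of the cyclopentane. C2 is set by the chair transition state, in which the (E)-oxocarbenium places the side chain equatorial and the trans ring fusion derived from the cis-diol places C7 on C7a equatorial, so that H2 and H7a end cis and C7a, which migrates with retention and never becomes trigonal, passes its configuration to C2; the new C3a centre (cis ring fusion) is removed in step 16. The step needs the vinyl group to win over the three other terminal alkenes and C7a to migrate instead of C5: only the vinyl group is held by the dioxolane within a six-membered chair reach of C2 and has the alkoxide push that ends the cation, the allyl groups would need seven-membered closures, and C5 is a poor migrating group because it is alpha to the C6 ketone whereas C7a bears oxygen. An excess of SnCl4 allows for binding by the 1,3-diketone.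

Step 16
Reactants: 24 cis-fused bicyclic diketone (2S,3aS,5S,7S,7aR) described in step 15
Product: 26 (2S,5S,7S)-5,7-diallyl-7-isobutyryl-5-methyl-2-[(2S)-2-(triethylsilyloxy)hex-5-en-2-yl]-3,7-dihydro-1-benzofuran-4,6(2H,5H)-dione, via silyl enol ether 25 (not isolated)
Conditions: Me3SiOTf (1.1 equiv), Et3N, CH2Cl2, −78 → 0 °C; then Pd(OAc)2 (1.1 equiv), MeCN, rt
Reagents that add atoms: none
Why: Saegusa–Ito oxidation: soft enolization should favour the C4 ketone, whose C3a–H is acidified by the β-oxygen, over the hindered isobutyryl group, and palladium bound on the convex face at C3a is syn to H7a and anti to O1, so β-hydride elimination (not β-alkoxide loss) should give the C3a=C7a vinylogous ester.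

Step 17
Reactants: 26 (2S,5S,7S)-triene described in step 16
Product: 27 (2S,5S,7S)-7-isobutyryl-5-methyl-5,7-bis(3-methylbut-2-enyl)-2-[(2S)-6-methyl-2-(triethylsilyloxy)hept-5-en-2-yl]-3,7-dihydro-1-benzofuran-4,6(2H,5H)-dione
Conditions: 2-methylbut-2-ene (large excess), second-generation Grubbs catalyst (10 mol%), CH2Cl2, 40 °C
Reagents that add atoms: 2-methylbut-2-ene, CC=C(C)C
Why: Threefold olefin cross-metathesis turns the two allyl groups and the butenyl chain into the prenyl-type termini in one operation; no stereocentre is involved.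

Step 18
Reactants: 27 silyl ether described in step 17
Product: 28 CNP0250451.1, (2S,5S,7S)-2-[(2S)-2-hydroxy-6-methylhept-5-en-2-yl]-7-isobutyryl-5-methyl-5,7-bis(3-methylbut-2-enyl)-3,7-dihydro-1-benzofuran-4,6(2H,5H)-dione
Conditions: HF·pyridine, pyridine, THF, 0 °C → rt
Reagents that add atoms: none
Why: Buffered fluoride desilylation frees the tertiary alcohol without base that could cleave the non-enolizable 1,3-diketone.

**Compound list**

1 | (R)-2-methylglycidol, (2R)-(2-methyloxiran-2-yl)methanol | C1[C@](C)(O1)CO | starting material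
2 | (S)-2-methylhex-5-ene-1,2-diol | C=CCC[C@](C)(O)CO | intermediate
3 | (S)-2-methyl-1,2-bis(triethylsilyloxy)hex-5-ene | C=CCC[C@](C)(O[Si](CC)(CC)CC)CO[Si](CC)(CC)CC | intermediate
4 | (S)-2-methyl-2-(triethylsilyloxy)hex-5-enal | C=CCC[C@](C)(O[Si](CC)(CC)CC)C=O | intermediate
5 | 2-allyl-2-methylcyclopentane-1,3-dione | C=CCC1(C)C(=O)CCC1=O | starting material
6 | (2R,3R)-2-allyl-3-hydroxy-2-methylcyclopentan-1-one (OH cis to allyl) | O[C@@H]1CCC(=O)[C@]1(C)CC=C | intermediate
7 | (2R,3R)-2-allyl-2-methyl-3-(triethylsilyloxy)cyclopentan-1-one | CC[Si](CC)(CC)O[C@@H]1CCC(=O)[C@]1(C)CC=C | intermediate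
8 | (1R,2R,3R)-2-allyl-2-methyl-3-(triethylsilyloxy)-1-vinylcyclopentan-1-ol | CC[Si](CC)(CC)O[C@@H]1CC[C@@](O)(C=C)[C@]1(C)CC=C | intermediate
9 | (1R,2R,3R)-2-allyl-2-methyl-1-vinylcyclopentane-1,3-diol (both OH cis to allyl) | O[C@@H]1CC[C@@](O)(C=C)[C@]1(C)CC=C | intermediate
10 | (2S,3R)-2-allyl-3-hydroxy-2-methyl-3-vinylcyclopentan-1-one | O=C1CC[C@@](O)(C=C)[C@]1(C)CC=C | intermediate
11 | (2S,3R)-2-allyl-2-methyl-3-(trimethylsilyloxy)-3-vinylcyclopentan-1-one | O=C1CC[C@@](O[Si](C)(C)C)(C=C)[C@]1(C)CC=C | intermediate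
12 | (2S,3R)-2-allyl-5-isobutyryl-2-methyl-3-(trimethylsilyloxy)-3-vinylcyclopentan-1-one (C5 epimers, enolized) | O=C1C(C(=O)C(C)C)C[C@@](O[Si](C)(C)C)(C=C)[C@]1(C)CC=C | intermediate
13 | (2S,3R)-2-allyl-3-hydroxy-5-isobutyryl-2-methyl-3-vinylcyclopentan-1-one (C5 epimers, enolized) | O=C1C(C(=O)C(C)C)C[C@@](O)(C=C)[C@]1(C)CC=C | intermediate
14 | (2S,3R)-2-allyl-3-hydroxy-5-isobutyryl-2-methyl-5-(phenylselanyl)-3-vinylcyclopentan-1-one | O=C1C([Se]c2ccccc2)(C(=O)C(C)C)C[C@@](O)(C=C)[C@]1(C)CC=C | intermediate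
15 | selenoxide of 14 | O=C1C([Se](=O)c2ccccc2)(C(=O)C(C)C)C[C@@](O)(C=C)[C@]1(C)CC=C | intermediate
16 | (4S,5S)-5-allyl-4-hydroxy-2-isobutyryl-5-methyl-4-vinylcyclopent-2-en-1-one | O=C1C(C(=O)C(C)C)=C[C@@](O)(C=C)[C@]1(C)CC=C | intermediate
17 | phenylboronic hemiester of 16 at the tertiary oxygen | O=C1C(C(=O)C(C)C)=C[C@@](OB(O)c2ccccc2)(C=C)[C@]1(C)CC=C | intermediate
18 | (3aS,6S,6aR)-6-allyl-4-isobutyryl-6-methyl-2-phenyl-6a-vinyl-tetrahydro-4H-cyclopenta[d][1,3,2]dioxaborol-5-one (cis-fused; C4 epimers, enolized) | O=C1C(C(=O)C(C)C)[C@@H]2OB(c3ccccc3)O[C@]2(C=C)[C@]1(C)CC=C | intermediate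
19 | (3aS,4S,6S,6aR)-4,6-diallyl-4-isobutyryl-6-methyl-2-phenyl-6a-vinyl-tetrahydro-4H-cyclopenta[d][1,3,2]dioxaborol-5-one | O=C1[C@](CC=C)(C(=O)C(C)C)[C@@H]2OB(c3ccccc3)O[C@]2(C=C)[C@]1(C)CC=C | intermediate
20 | (2S,3R,4S,5S)-2,5-diallyl-3,4-dihydroxy-5-isobutyryl-2-methyl-3-vinylcyclopentan-1-one | O=C1[C@](CC=C)(C(=O)C(C)C)[C@H](O)[C@@](O)(C=C)[C@]1(C)CC=C | intermediate
21 | (3aS,4S,6S,6aR)-4,6-diallyl-4-isobutyryl-6-methyl-2-[(2S)-2-(triethylsilyloxy)hex-5-en-2-yl]-6a-vinyl-tetrahydro-4H-cyclopenta[d][1,3]dioxol-5-one (both acetal epimers) | O=C1[C@](CC=C)(C(=O)C(C)C)[C@@H]2OC(O[C@]2(C=C)[C@]1(C)CC=C)[C@](C)(CCC=C)O[Si](CC)(CC)CC | intermediate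
22 | oxocarbenium ion on O1 with the tertiary oxygen bound as tetrachlorostannate (zwitterion) | O=C1[C@](CC=C)(C(=O)C(C)C)[C@H]([O+]=C[C@](C)(CCC=C)O[Si](CC)(CC)CC)[C@@](O[Sn-](Cl)(Cl)(Cl)Cl)(C=C)[C@]1(C)CC=C | intermediate
23 | oxanyl cation (cation at C3a, trans-fused to the cyclopentane, stannate on the carbinol oxygen) | O=C1[C@](CC=C)(C(=O)C(C)C)[C@@H]2O[C@@H](C[CH+][C@@]2(O[Sn-](Cl)(Cl)(Cl)Cl)[C@]1(C)CC=C)[C@](C)(CCC=C)O[Si](CC)(CC)CC | intermediate
24 | (2S,3aS,5S,7S,7aR)-5,7-diallyl-7-isobutyryl-5-methyl-2-[(2S)-2-(triethylsilyloxy)hex-5-en-2-yl]hexahydro-1-benzofuran-4,6(2H,5H)-dione (cis-fused) | C=CCC[C@](C)(O[Si](CC)(CC)CC)[C@@H]1C[C@H]2[C@@H](O1)[C@@](CC=C)(C(=O)C(C)C)C(=O)[C@@](C)(CC=C)C2=O | intermediate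
25 | (2S,5S,7S,7aR)-5,7-diallyl-7-isobutyryl-5-methyl-2-[(2S)-2-(triethylsilyloxy)hex-5-en-2-yl]-4-(trimethylsilyloxy)-3,5,7,7a-tetrahydro-1-benzofuran-6(2H)-one | C=CCC[C@](C)(O[Si](CC)(CC)CC)[C@@H]1CC2=C(O[Si](C)(C)C)[C@](C)(CC=C)C(=O)[C@](CC=C)(C(=O)C(C)C)[C@@H]2O1 | intermediate
26 | (2S,5S,7S)-5,7-diallyl-7-isobutyryl-5-methyl-2-[(2S)-2-(triethylsilyloxy)hex-5-en-2-yl]-3,7-dihydro-1-benzofuran-4,6(2H,5H)-dione | C=CCC[C@](C)(O[Si](CC)(CC)CC)[C@@H]1CC2=C(O1)[C@@](CC=C)(C(=O)C(C)C)C(=O)[C@@](C)(CC=C)C2=O | intermediate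
27 | (2S,5S,7S)-7-isobutyryl-5-methyl-5,7-bis(3-methylbut-2-enyl)-2-[(2S)-6-methyl-2-(triethylsilyloxy)hept-5-en-2-yl]-3,7-dihydro-1-benzofuran-4,6(2H,5H)-dione | CC(C)=CCC[C@](C)(O[Si](CC)(CC)CC)[C@@H]1CC2=C(O1)[C@@](CC=C(C)C)(C(=O)C(C)C)C(=O)[C@@](C)(CC=C(C)C)C2=O | intermediate
28 | CNP0250451.1, (2S,5S,7S)-2-[(2S)-2-hydroxy-6-methylhept-5-en-2-yl]-7-isobutyryl-5-methyl-5,7-bis(3-methylbut-2-enyl)-3,7-dihydro-1-benzofuran-4,6(2H,5H)-dione | CC(C)=CCC[C@](C)(O)[C@@H]1CC2=C(O1)[C@@](CC=C(C)C)(C(=O)C(C)C)C(=O)[C@@](C)(CC=C(C)C)C2=O | target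

**Count and risks**

Total steps: 18. Longest linear sequence: 15 steps (steps 4 to 18, from 5); the aldehyde 4 is made in 3 steps and joins at step 14.

Steps most likely to fail:

1. Step 15 (key step). The oxocarbenium ion may be captured by the terminal alkene of the hexenyl chain (6-endo closure to a cyclohexyl cation) faster than by the vinyl group, or the Lewis acid may be held by the 1,3-diketone so that ionization stalls. Fallback: the chain alkene is masked as a vicinal dibromide, so that only the vinyl group can answer the cation. Setting out from 3, bromine (pyridine, CH2Cl2, −78 °C) should give the dibromide F1. Swern oxidation as in step 3 should give the dibromo aldehyde F2, and acetalization with 20 as in step 14 the dibromo acetal F3. SnCl4 as in step 15 should give the ring-expanded dibromide F4. Zinc dust (AcOH, EtOH, 0 °C) then restores the alkene and the route is rejoined at 24.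

2. Step 11. Hemiester formation at the hindered tertiary hydroxyl may be slower than hydration or self-condensation of the doubly activated enone. Fallback: a carbon tether replaces the boron tether. Setting out from 16, benzaldehyde (excess) and KOC(CH3)3 (catalytic) in THF at 0 °C should form the hemiacetal alkoxide, which can add to C7a only in the same cis sense and gives the benzylidene acetal F5. Allylation as in step 12 should give the allylated benzylidene acetal F6. Acidic hydrolysis (AcOH, H2O, THF, 40 °C) releases the diol and the route is rejoined at 20.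

3. Step 16. The isobutyryl ketone may enolize in competition with the C4 ketone, and the palladium enolate may lose the hydride from C3 instead of C7a. Fallback: the selectivity is moved from the enolization to the oxidant. Setting out from 24, excess Me3SiOTf and Et3N should silylate both ketones to give the bis(silyl enol ether) F7. DDQ (1 equiv, 2,6-lutidine, CH2Cl2, 0 °C) should abstract hydride only from C7a–H, the one C–H that is both allylic to an enol ether and alpha to oxygen, giving the vinylogous ester F8 with the isobutyryl group still as its silyl enol ether. Dilute aqueous acid then hydrolyses that enol ether and the route is rejoined at 26.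

**Further compounds**

F1 | step 15 | (2S)-5,6-dibromo-2-methyl-1,2-bis(triethylsilyloxy)hexane (both C5 epimers) | BrCC(Br)CC[C@](C)(O[Si](CC)(CC)CC)CO[Si](CC)(CC)CC
F2 | step 15 | (2S)-5,6-dibromo-2-methyl-2-(triethylsilyloxy)hexanal | BrCC(Br)CC[C@](C)(O[Si](CC)(CC)CC)C=O
F3 | step 15 | dibromo analogue of acetal 21 (side chain 5,6-dibromo-2-(triethylsilyloxy)hexan-2-yl) | O=C1[C@](CC=C)(C(=O)C(C)C)[C@@H]2OC(O[C@]2(C=C)[C@]1(C)CC=C)[C@](C)(CCC(Br)CBr)O[Si](CC)(CC)CC
F4 | step 15 | dibromo analogue of bicyclic diketone 24 | BrCC(Br)CC[C@](C)(O[Si](CC)(CC)CC)[C@@H]1C[C@H]2[C@@H](O1)[C@@](CC=C)(C(=O)C(C)C)C(=O)[C@@](C)(CC=C)C2=O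
F5 | step 11 | (3aS,6S,6aR)-6-allyl-4-isobutyryl-6-methyl-2-phenyl-6a-vinyl-tetrahydro-4H-cyclopenta[d][1,3]dioxol-5-one (benzylidene acetal; C2 and C4 epimers) | O=C1C(C(=O)C(C)C)[C@@H]2OC(c3ccccc3)O[C@]2(C=C)[C@]1(C)CC=C
F6 | step 11 | (3aS,4S,6S,6aR)-4,6-diallyl-4-isobutyryl-6-methyl-2-phenyl-6a-vinyl-tetrahydro-4H-cyclopenta[d][1,3]dioxol-5-one | O=C1[C@](CC=C)(C(=O)C(C)C)[C@@H]2OC(c3ccccc3)O[C@]2(C=C)[C@]1(C)CC=C
F7 | step 16 | bis(trimethylsilyl enol ether) of 24 (C3a=C4 and the isobutyryl group) | C=CCC[C@](C)(O[Si](CC)(CC)CC)[C@@H]1CC2=C(O[Si](C)(C)C)[C@](C)(CC=C)C(=O)[C@](CC=C)(C(O[Si](C)(C)C)=C(C)C)[C@@H]2O1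
F8 | step 16 | trimethylsilyl enol ether of 26 at the isobutyryl group | C=CCC[C@](C)(O[Si](CC)(CC)CC)[C@@H]1CC2=C(O1)[C@@](CC=C)(C(O[Si](C)(C)C)=C(C)C)C(=O)[C@@](C)(CC=C)C2=O
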